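**Plan**

1. Retrosynthesis: the pyrone C3–CH2 bond is cut first (hydroxypyrone plus the ortho-quinone methide of an o-hydroxybenzyl alcohol), then the C5'–C(=O) bond (acyl shift from O4'), then the arene bonds C3'–C4', C1'–C2' and C4'–C5'. This unravels the benzene ring into a 3-methoxycyclobutenone and a siloxyalkyne.
2. Enabling feature: the benzene ring carries oxygen on C2', C4' and C6' in three different states (OH, OH, OMe), prenyl on C3' between the two hydroxyl carbons, and C5' as its last open carbon. These map onto alkyne C–OSi, ketene C=O, cyclobutenone C3–OMe, alkyne C–prenyl and cyclobutenone C4H2.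
3. Forward: cyclobutenone 5 (chloroacetal, methoxyacetylide, hydroxymethylation/silylation, ketene [2+2]) and siloxyalkyne 10 (ester ynolate) are fused in step 5, which forms the benzene ring.
4. O-Isobutyrylation and photo-Fries shift to C5' follow, then fluoride desilylation and union with pyrone 24 (ring closed separately from pentan-3-one and malonyl dichloride) through the quinone methide.
5. Stereochemistry: the target has no stereocentre and no stereogenic double bond, so nothing has to be controlled; the transient stereocentres of 12, 18 and 23 disappear.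

Key step: step 5

Remark: the arene is numbered C1' (carbon bearing the CH2 bridge), C2' (OH), C3' (prenyl), C4' (OH), C5' (isobutyryl), C6' (OMe). The pyrone is numbered O1, C2 (C=O), C3 (bridge), C4 (OH), C5 (Me), C6 (Et). Ketene gas is assumed to come from a laboratory acetone-pyrolysis generator.

**Route**

Step 1
Reactants: 1 2-chloro-1,1-dimethoxyethane (chloroacetaldehyde dimethyl acetal)
Product: 4 tert-butyl[(3-methoxyprop-2-yn-1-yl)oxy]dimethylsilane, via lithium methoxyethynide 2 (not isolated), via lithium 3-methoxyprop-2-yn-1-olate 3 (not isolated)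
Conditions: LiNEt2 (3.3 equiv), THF, 0 °C; (CH2O)n, −78 → 0 °C; TBSCl, DMAP (cat.), 0 °C → rt; chromatography on Et3N-deactivated silica
Reagents that add atoms: formaldehyde (as paraformaldehyde), C=O; tert-butyldimethylsilyl chloride, CC(C)(C)[Si](C)(C)Cl
Why: Three equivalents of amide base remove methanol and HCl from the chloroacetal and deprotonate the resulting methoxyacetylene (the standard alkoxyacetylide synthesis), the acetylide hydroxymethylates with formaldehyde, and silylating the lithium alkoxide in the same flask avoids handling the acid-labile ynol ether alcohol.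

Step 2
Reactants: 4 tert-butyl[(3-methoxyprop-2-yn-1-yl)oxy]dimethylsilane
Product: 5 2-[(tert-butyldimethylsilyloxy)methyl]-3-methoxycyclobut-2-en-1-one
Conditions: ketene (excess, from acetone pyrolysis), CH2Cl2, 0 °C → rt
Reagents that add atoms: ketene, C=C=O
Why: In this ketene–ynol ether [2+2] cycloaddition the nucleophilic β-carbon of the alkoxyalkyne attacks the ketene carbonyl carbon and the zwitterion closes at the oxocarbenium carbon, which places methoxy on C3 and the silyloxymethyl group on C2.

Step 3
Reactants: 6 4-methylpent-3-enoic acid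
Product: 7 ethyl 4-methylpent-3-enoate
Conditions: EtI, K2CO3, DMF, rt
Reagents that add atoms: iodoethane, CCI
Why: SN2 O-alkylation of the carboxylate under basic conditions avoids the acid-induced lactonisation and double-bond migration that a Fischer esterification of this β,γ-unsaturated acid would risk.

Step 4
Reactants: 7 ethyl 4-methylpent-3-enoate
Product: 10 triisopropyl[(5-methylhex-4-en-1-yn-1-yl)oxy]silane, via dibromo enolate 8 (not isolated), via lithium ynolate 9 (not isolated)
Conditions: CH2Br2, lithium 2,2,6,6-tetramethylpiperidide, THF, −78 °C; LiN(SiMe3)2, −78 °C; n-BuLi, −78 → 25 °C; TIPSCl, −78 → 0 °C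
Reagents that add atoms: dibromomethane, BrCBr; triisopropylsilyl chloride, CC(C)[Si](Cl)(C(C)C)C(C)C
Why: In this Kowalski ester homologation LiCHBr2 adds to the ester, the dibromo ketone enolate undergoes bromine–lithium exchange and carbenoid rearrangement to the ynolate, and the bulky silyl chloride traps the ynolate on oxygen.

Step 5
Reactants: 5 2-[(tert-butyldimethylsilyloxy)methyl]-3-methoxycyclobut-2-en-1-one; 10 triisopropyl[(5-methylhex-4-en-1-yn-1-yl)oxy]silane
Product: 15 4-[(tert-butyldimethylsilyloxy)methyl]-5-methoxy-2-(3-methylbut-2-en-1-yl)-3-(triisopropylsilyloxy)phenol, via vinylketene 11 (not isolated), via 4-vinylcyclobutenone 12 (not isolated), via dienylketene 13 (not isolated), via cyclohexa-2,4-dienone 14 (not isolated)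
Conditions: 5 (1.0 equiv), 10 (1.2 equiv), toluene, 80 → 130 °C, sealed tube, under argon
Reagents that add atoms: none
Why: Heat opens 5 by 4π electrocyclic cleavage of its C1–C4 bond to (1-methoxyvinyl)ketene 11, whose ketene C=C adds [2+2] to siloxyalkyne 10 to give 4-vinylcyclobutenone 12. A second, reversible 4π opening gives dienylketene 13, which closes the benzene ring by 6π electrocyclisation between the ketene carbon and the CH2 terminus (bond C4'–C5'), and enolisation of dienone 14 should deliver phenol 15. The closest known reaction is the Danheiser benzannulation of cyclobutenones with trialkylsilyloxyalkynes, the established route to differentially protected resorcinols. No stereocentre is created, since 12 forms as a racemate and its stereocentre is lost on ring opening. The selectivity needed is the orientation of the ketene–alkyne [2+2]: the polarised ynol ether uses its prenyl-bearing β-carbon as nucleophile toward the ketene carbonyl carbon (C3'–C4'), so the silyloxy carbon joins the ketene α-carbon (C1'–C2') and prenyl ends between the two new oxygens. Because C4 of 5 is the only CH2, the arene keeps one unsubstituted carbon (C5') next to the free hydroxyl.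

Step 6
Reactants: 15 4-[(tert-butyldimethylsilyloxy)methyl]-5-methoxy-2-(3-methylbut-2-en-1-yl)-3-(triisopropylsilyloxy)phenol; 16 2-methylpropanoyl chloride (isobutyryl chloride)
Product: 17 4-[(tert-butyldimethylsilyloxy)methyl]-5-methoxy-2-(3-methylbut-2-en-1-yl)-3-(triisopropylsilyloxy)phenyl 2-methylpropanoate
Conditions: Et3N, DMAP (cat.), CH2Cl2, 0 °C
Reagents that add atoms: none
Why: DMAP-catalysed O-acylation of the only free phenol is routine, and both silyl ethers and the alkene are inert to it.

Step 7
Reactants: 17 4-[(tert-butyldimethylsilyloxy)methyl]-5-methoxy-2-(3-methylbut-2-en-1-yl)-3-(triisopropylsilyloxy)phenyl 2-methylpropanoate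
Product: 19 1-[3-[(tert-butyldimethylsilyloxy)methyl]-6-hydroxy-2-methoxy-5-(3-methylbut-2-en-1-yl)-4-(triisopropylsilyloxy)phenyl]-2-methylpropan-1-one, via acyl dienone 18 (not isolated)
Conditions: hν (254 nm, quartz), degassed cyclohexane, rt
Reagents that add atoms: none
Why: In this photo-Fries rearrangement the excited aryl ester homolyses at the O–acyl bond and the caged phenoxyl/isobutyryl radical pair can recombine productively only at C5', because the other ortho carbon (C3') and the para carbon (C1') are substituted, while the neutral conditions spare the silyl ethers and the prenyl group.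

Step 8
Reactants: 19 1-[3-[(tert-butyldimethylsilyloxy)methyl]-6-hydroxy-2-methoxy-5-(3-methylbut-2-en-1-yl)-4-(triisopropylsilyloxy)phenyl]-2-methylpropan-1-one
Product: 20 1-[2,4-dihydroxy-5-(hydroxymethyl)-6-methoxy-3-(3-methylbut-2-en-1-yl)phenyl]-2-methylpropan-1-one
Conditions: Bu4NF (2.5 equiv), AcOH (2.5 equiv), THF, 0 °C → rt; crude product used at once
Reagents that add atoms: none
Why: Fluoride cleaves the aryl TIPS ether and the primary TBS ether through Si–F bond formation, and the acetic acid buffer keeps the phenols protonated so that the sensitive hydroxybenzyl alcohol does not ionise during the deprotection.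

Step 9
Reactants: 21 pentan-3-one
Product: 22 (Z)-trimethyl(pent-2-en-3-yloxy)silane (the E isomer, if present, reacts alike)
Conditions: Me3SiCl, Et3N, DMF, 80 °C
Reagents that add atoms: chlorotrimethylsilane, C[Si](C)(C)Cl
Why: Silyl enol ether formation under equilibrating amine conditions is standard, and the symmetrical ketone removes any regiochemical question.

Step 10
Reactants: 22 (Z)-trimethyl(pent-2-en-3-yloxy)silane
Product: 24 6-ethyl-4-hydroxy-5-methyl-2H-pyran-2-one, via diketo acid chloride 23 (not isolated)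
Conditions: CH2(COCl)2 (1.0 equiv), Et2O, −78 °C → rt
Reagents that add atoms: malonyl dichloride, O=C(Cl)CC(=O)Cl
Why: C-Acylation of the silyl enol ether by malonyl dichloride followed by ring closure of the enol oxygen onto the second acid chloride is the established one-flask route to 4-hydroxy-2-pyrones, and it places methyl on C5 and ethyl on C6.

Step 11
Reactants: 20 1-[2,4-dihydroxy-5-(hydroxymethyl)-6-methoxy-3-(3-methylbut-2-en-1-yl)phenyl]-2-methylpropan-1-one; 24 6-ethyl-4-hydroxy-5-methyl-2H-pyran-2-one
Product: 26 6-ethyl-4-hydroxy-3-{[2,4-dihydroxy-6-methoxy-3-(3-methylbut-2-en-1-yl)-5-(2-methylpropanoyl)phenyl]methyl}-5-methyl-2H-pyran-2-one (CNP0149198.0), via ortho-quinone methide 25 (not isolated)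
Conditions: 24 (3 equiv), NaOAc, AcOH, 60 °C
Reagents that add atoms: none
Why: Loss of water from the electron-rich o-hydroxybenzyl alcohol gives ortho-quinone methide 25, to which the hydroxypyrone adds through its nucleophilic C3 (Michael addition with rearomatisation), and excess pyrone should outrun self-condensation because the arene has no free ring carbon.

**Compound list**

1 | 2-chloro-1,1-dimethoxyethane | COC(CCl)OC | starting material
2 | lithium methoxyethynide | [Li+].[C-]#COC | intermediate (not isolated)
3 | lithium 3-methoxyprop-2-yn-1-olate | [Li+].[O-]CC#COC | intermediate (not isolated)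
4 | tert-butyl[(3-methoxyprop-2-yn-1-yl)oxy]dimethylsilane | COC#CCO[Si](C)(C)C(C)(C)C | intermediate
5 | 2-[(tert-butyldimethylsilyloxy)methyl]-3-methoxycyclobut-2-en-1-one | COC1=C(CO[Si](C)(C)C(C)(C)C)C(=O)C1 | intermediate
6 | 4-methylpent-3-enoic acid | CC(C)=CCC(=O)O | starting material
7 | ethyl 4-methylpent-3-enoate | CCOC(=O)CC=C(C)C | intermediate
8 | lithium 1,1-dibromo-5-methylhexa-1,4-dien-2-olate | [Li+].[O-]C(CC=C(C)C)=C(Br)Br | intermediate (not isolated)
9 | lithium 5-methylhex-4-en-1-yn-1-olate | [Li+].[O-]C#CCC=C(C)C | intermediate (not isolated)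
10 | triisopropyl[(5-methylhex-4-en-1-yn-1-yl)oxy]silane | CC(C)=CCC#CO[Si](C(C)C)(C(C)C)C(C)C | intermediate
11 | 2-[(tert-butyldimethylsilyloxy)methyl]-3-methoxybuta-1,3-dien-1-one | C=C(OC)C(CO[Si](C)(C)C(C)(C)C)=C=O | intermediate (not isolated)
12 | 4-[(tert-butyldimethylsilyloxy)methyl]-4-(1-methoxyethenyl)-2-(3-methylbut-2-en-1-yl)-3-(triisopropylsilyloxy)cyclobut-2-en-1-one (racemic) | O=C1C(CC=C(C)C)=C(O[Si](C(C)C)(C(C)C)C(C)C)C1(CO[Si](C)(C)C(C)(C)C)C(OC)=C | intermediate (not isolated)
13 | (3E)-4-[(tert-butyldimethylsilyloxy)methyl]-5-methoxy-2-(3-methylbut-2-en-1-yl)-3-(triisopropylsilyloxy)hexa-1,3,5-trien-1-one | O=C=C(CC=C(C)C)/C(O[Si](C(C)C)(C(C)C)C(C)C)=C(CO[Si](C)(C)C(C)(C)C)\C(OC)=C | intermediate (not isolated)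
14 | 4-[(tert-butyldimethylsilyloxy)methyl]-5-methoxy-2-(3-methylbut-2-en-1-yl)-3-(triisopropylsilyloxy)cyclohexa-2,4-dien-1-one | O=C1CC(OC)=C(CO[Si](C)(C)C(C)(C)C)C(O[Si](C(C)C)(C(C)C)C(C)C)=C1CC=C(C)C | intermediate (not isolated)
15 | 4-[(tert-butyldimethylsilyloxy)methyl]-5-methoxy-2-(3-methylbut-2-en-1-yl)-3-(triisopropylsilyloxy)phenol | COc1cc(O)c(CC=C(C)C)c(O[Si](C(C)C)(C(C)C)C(C)C)c1CO[Si](C)(C)C(C)(C)C | intermediate
16 | 2-methylpropanoyl chloride | CC(C)C(=O)Cl | starting material
17 | 4-[(tert-butyldimethylsilyloxy)methyl]-5-methoxy-2-(3-methylbut-2-en-1-yl)-3-(triisopropylsilyloxy)phenyl 2-methylpropanoate | COc1cc(OC(=O)C(C)C)c(CC=C(C)C)c(O[Si](C(C)C)(C(C)C)C(C)C)c1CO[Si](C)(C)C(C)(C)C | intermediate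
18 | 4-[(tert-butyldimethylsilyloxy)methyl]-5-methoxy-2-(3-methylbut-2-en-1-yl)-6-(2-methylpropanoyl)-3-(triisopropylsilyloxy)cyclohexa-2,4-dien-1-one (racemic) | O=C1C(CC=C(C)C)=C(O[Si](C(C)C)(C(C)C)C(C)C)C(CO[Si](C)(C)C(C)(C)C)=C(OC)C1C(=O)C(C)C | intermediate (not isolated)
19 | 1-[3-[(tert-butyldimethylsilyloxy)methyl]-6-hydroxy-2-methoxy-5-(3-methylbut-2-en-1-yl)-4-(triisopropylsilyloxy)phenyl]-2-methylpropan-1-one | COc1c(CO[Si](C)(C)C(C)(C)C)c(O[Si](C(C)C)(C(C)C)C(C)C)c(CC=C(C)C)c(O)c1C(=O)C(C)C | intermediate
20 | 1-[2,4-dihydroxy-5-(hydroxymethyl)-6-methoxy-3-(3-methylbut-2-en-1-yl)phenyl]-2-methylpropan-1-one | COc1c(CO)c(O)c(CC=C(C)C)c(O)c1C(=O)C(C)C | intermediate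
21 | pentan-3-one | CCC(=O)CC | starting material
22 | (Z)-trimethyl(pent-2-en-3-yloxy)silane | C/C=C(\O[Si](C)(C)C)CC | intermediate
23 | 4-methyl-3,5-dioxoheptanoyl chloride (racemic) | CCC(=O)C(C)C(=O)CC(=O)Cl | intermediate (not isolated)
24 | 6-ethyl-4-hydroxy-5-methyl-2H-pyran-2-one | CCc1oc(=O)cc(O)c1C | intermediate
25 | 3-hydroxy-5-methoxy-6-methylidene-2-(3-methylbut-2-en-1-yl)-4-(2-methylpropanoyl)cyclohexa-2,4-dien-1-one | C=C1C(=O)C(CC=C(C)C)=C(O)C(C(=O)C(C)C)=C1OC | intermediate (not isolated)
26 | 6-ethyl-4-hydroxy-3-{[2,4-dihydroxy-6-methoxy-3-(3-methylbut-2-en-1-yl)-5-(2-methylpropanoyl)phenyl]methyl}-5-methyl-2H-pyran-2-one | CCc1oc(=O)c(Cc2c(O)c(CC=C(C)C)c(O)c(C(=O)C(C)C)c2OC)c(O)c1C | target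

**Step count and risks**

Total steps: 11. Longest linear sequence: 7 steps (1, 2, 5, 6, 7, 8, 11; equally 3, 4, 5, 6, 7, 8, 11).

Steps most likely to fail:

Step 5 (benzannulation). The donor-stabilised cyclobutenone may open only at temperatures at which the siloxyalkyne degrades, or the vinylketene may acylate phenol already formed, so that the cascade stalls. The fallback replaces ring synthesis by substitution of a preformed phloroglucinol ether; it sets out from isobutyryl chloride 16 and rejoins the route at target 26. Friedel–Crafts acylation of commercial 5-methoxybenzene-1,3-diol with 16 (AlCl3, CH2Cl2/PhNO2) should give, after removal of the 2,6-dihydroxy-4-methoxy isomer, 1-(2,4-dihydroxy-6-methoxyphenyl)-2-methylpropan-1-one F1. C-Alkylation of its phenoxide with 1-bromo-3-methylbut-2-ene (aqueous KOH, 0 °C) at the carbon between the two hydroxyls should give 1-[2,4-dihydroxy-6-methoxy-3-(3-methylbut-2-en-1-yl)phenyl]-2-methylpropan-1-one F2, to be separated from O-alkylated and doubly alkylated material. Pyrone 24 with dimethylmethylideneammonium iodide should form the Mannich base 3-[(dimethylamino)methyl]-6-ethyl-4-hydroxy-5-methyl-2H-pyran-2-one F3, which loses dimethylamine to 6-ethyl-5-methyl-3-methylidene-2H-pyran-2,4(3H)-dione F4. Conjugate addition of F2 through its only free ring carbon to F4 then gives 26. This reserve route gives up the regiocontrol that the ring synthesis provides.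

Step 7 (photo-Fries shift). The radical pair may escape the solvent cage and return phenol 15, the acyl radical may lose CO, or the arene and prenyl chromophores may undergo secondary photochemistry. The fallback builds the ketone by polar steps; it sets out from phenol 15 and returns at ketone 19. Magnesium phenoxide-directed ortho-formylation (MgCl2, Et3N, paraformaldehyde, MeCN, reflux) should give 5-[(tert-butyldimethylsilyloxy)methyl]-2-hydroxy-6-methoxy-3-(3-methylbut-2-en-1-yl)-4-(triisopropylsilyloxy)benzaldehyde F5. Addition of i-PrMgCl (excess, THF, −20 °C) should give racemic 4-[(tert-butyldimethylsilyloxy)methyl]-6-(1-hydroxy-2-methylpropyl)-5-methoxy-2-(3-methylbut-2-en-1-yl)-3-(triisopropylsilyloxy)phenol F6. Oxidation of the benzylic alcohol with MnO2 in CH2Cl2 then gives 19.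

Step 11 (quinone methide union). The ionised benzylic position may lose formaldehyde or be captured at an ipso carbon of a second arene, and acid may add a flanking hydroxyl across the prenyl double bond to form a chroman. The fallback moves the benzylic carbon to the aldehyde oxidation level; it sets out from triol 20 and returns at target 26. Oxidation with MnO2 (CH2Cl2, rt) should give 2,4-dihydroxy-6-methoxy-3-(3-methylbut-2-en-1-yl)-5-(2-methylpropanoyl)benzaldehyde F7. Three-component reductive alkylation with pyrone 24 and diethyl 2,6-dimethyl-1,4-dihydropyridine-3,5-dicarboxylate (L-proline cat., CH2Cl2, rt) should pass through the Knoevenagel adduct 3-{[2,4-dihydroxy-6-methoxy-3-(3-methylbut-2-en-1-yl)-5-(2-methylpropanoyl)phenyl]methylidene}-6-ethyl-5-methyl-2H-pyran-2,4(3H)-dione F8 (alkene geometry undefined), whose transfer hydrogenation by the dihydropyridine gives 26.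

**Further compounds**

F1 | step 5 | 1-(2,4-dihydroxy-6-methoxyphenyl)-2-methylpropan-1-one | COc1cc(O)cc(O)c1C(=O)C(C)C
F2 | step 5 | 1-[2,4-dihydroxy-6-methoxy-3-(3-methylbut-2-en-1-yl)phenyl]-2-methylpropan-1-one | COc1cc(O)c(CC=C(C)C)c(O)c1C(=O)C(C)C
F3 | step 5 | 3-[(dimethylamino)methyl]-6-ethyl-4-hydroxy-5-methyl-2H-pyran-2-one | CCc1oc(=O)c(CN(C)C)c(O)c1C
F4 | step 5 | 6-ethyl-5-methyl-3-methylidene-2H-pyran-2,4(3H)-dione | CCC1=C(C)C(=O)C(=C)C(=O)O1
F5 | step 7 | 5-[(tert-butyldimethylsilyloxy)methyl]-2-hydroxy-6-methoxy-3-(3-methylbut-2-en-1-yl)-4-(triisopropylsilyloxy)benzaldehyde | COc1c(CO[Si](C)(C)C(C)(C)C)c(O[Si](C(C)C)(C(C)C)C(C)C)c(CC=C(C)C)c(O)c1C=O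
F6 | step 7 | 4-[(tert-butyldimethylsilyloxy)methyl]-6-(1-hydroxy-2-methylpropyl)-5-methoxy-2-(3-methylbut-2-en-1-yl)-3-(triisopropylsilyloxy)phenol (racemic) | COc1c(CO[Si](C)(C)C(C)(C)C)c(O[Si](C(C)C)(C(C)C)C(C)C)c(CC=C(C)C)c(O)c1C(O)C(C)C
F7 | step 11 | 2,4-dihydroxy-6-methoxy-3-(3-methylbut-2-en-1-yl)-5-(2-methylpropanoyl)benzaldehyde | COc1c(C=O)c(O)c(CC=C(C)C)c(O)c1C(=O)C(C)C
F8 | step 11 | 3-{[2,4-dihydroxy-6-methoxy-3-(3-methylbut-2-en-1-yl)-5-(2-methylpropanoyl)phenyl]methylidene}-6-ethyl-5-methyl-2H-pyran-2,4(3H)-dione (alkene geometry undefined) | CCC1=C(C)C(=O)C(=Cc2c(O)c(CC=C(C)C)c(O)c(C(=O)C(C)C)c2OC)C(=O)O1
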